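- Retrosynthesis: both hydroxyquinones are unmasked last. Ring B comes from a 1,2,4-trimethoxyarene and ring A from a phenol whose para carbon is still C–H; the two future quinone hydroxyls are carried as an ethyl ether (ring A) and a methyl ether (ring B).
- Going round ring A from the carbon that bears the 2-methoxyphenethyl chain, the atoms are: chain carbon, axis carbon, first carbonyl carbon, C-methyl carbon, C-hydroxyl carbon, second carbonyl carbon. The oxygen/methyl/oxygen triad that follows the axis carbon is what a ketene carbonyl and 1-ethoxypropyne deliver, and the second carbonyl carbon is para to the first, so it can be oxygenated afterwards. Ring A is therefore cut at three bonds (first carbonyl to C-methyl, C-hydroxyl to second carbonyl, first carbonyl to axis), giving a vinylketene (from an unsaturated diazoketone) and the ynol ether.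
- The diazoketone is cut at its C=C (Horner–Wadsworth–Emmons, HWE) into the hexasubstituted ring B aldehyde and an alkylated phosphonoacetate; ring B goes back to 3,5-dimethoxy-4-methylbenzaldehyde.
- Forward: ring B is completed (steps 1–6), the acrylate with the anisylethyl chain is attached (steps 7–10), the diazoketone is made (step 12), and ring A is built last onto the alkene carbon that already carries ring B (step 13). Two oxidations and one hydrolysis finish the route.
- Stereochemistry: there are no stereocentres. The only stereo-element that matters is the E alkene from the HWE step, which keeps ring B outside the closing triene. The biaryl axis forms without control.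

Key step: step 13

Assumption: the target is drawn without an axial descriptor, so the hindered axis between ring A and ring B is treated as unspecified and the compound is made racemic about it.

**Route**

Step 1
Reactants: 1 3,5-dimethoxy-4-methylbenzaldehyde; 2 diethyl benzylphosphonate
Product: 3 1,3-dimethoxy-2-methyl-5-[(E)-2-phenylethenyl]benzene
Conditions: KOt-Bu, THF, 0 °C to rt
Reagents that add atoms: none
Why: HWE olefination of an unhindered aryl aldehyde with a benzylphosphonate anion should give the (E)-stilbene.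

Step 2
Reactants: 3 (E)-stilbene
Product: 4 1,3-dimethoxy-2-methyl-5-(2-phenylethyl)benzene
Conditions: H2 (1 atm), Pd/C, EtOAc, rt
Reagents that add atoms: none
Why: Heterogeneous catalytic hydrogenation saturates the stilbene C=C and leaves arenes and aryl ethers alone.

Step 3
Reactants: 4 bibenzyl
Product: 5 2,4-dimethoxy-3-methyl-6-(2-phenylethyl)benzaldehyde
Conditions: POCl3, DMF, 0 to 70 °C; then H2O
Reagents that add atoms: N,N-dimethylformamide CN(C)C=O (formyl carbon); water O (formyl oxygen)
Why: Vilsmeier–Haack formylation should go to one of the two equivalent free positions, each ortho to one methoxy and para to the other, while the side-chain phenyl ring is unactivated.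

Step 4
Reactants: 5 aldehyde
Product: 7 2,4-dimethoxy-3-methyl-6-(2-phenylethyl)phenol, via aryl formate 6 (not isolated)
Conditions: mCPBA, CH2Cl2, 0 °C to rt; aq. NaHCO3 wash; then K2CO3 (cat.), MeOH, rt
Reagents that add atoms: 3-chloroperoxybenzoic acid OOC(=O)c1cccc(Cl)c1
Why: In this Baeyer–Villiger (Dakin-type) oxidation the electron-rich aryl group migrates to give the formate, which mild methanolysis cleaves to the phenol.

Step 5
Reactants: 7 phenol
Product: 8 1,3,4-trimethoxy-2-methyl-5-(2-phenylethyl)benzene
Conditions: MeI, K2CO3, acetone, reflux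
Reagents that add atoms: iodomethane CI
Why: Williamson ether synthesis on a phenoxide is reliable even with two ortho substituents.

Step 6
Reactants: 8 trimethoxyarene
Product: 9 2,4,5-trimethoxy-3-methyl-6-(2-phenylethyl)benzaldehyde
Conditions: Cl2CHOMe, TiCl4, CH2Cl2, −78 to 0 °C; then H2O
Reagents that add atoms: dichloromethyl methyl ether COC(Cl)Cl (formyl carbon); water O (formyl oxygen)
Why: Rieche formylation can only attack the single remaining position of the electron-rich ring, which is ortho to one methoxy and para to another, as in known formylations of pentasubstituted polymethoxytoluenes.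

Step 7
Reactants: 10 2-(2-methoxyphenyl)ethanol
Product: 11 1-(2-iodoethyl)-2-methoxybenzene
Conditions: I2, PPh3, imidazole, CH2Cl2, 0 °C to rt
Reagents that add atoms: iodine II
Why: Appel-type iodination converts the primary alcohol by SN2 displacement of its alkoxyphosphonium ion.

Step 8
Reactants: 12 triethyl phosphonoacetate; 11 iodide
Product: 13 ethyl 2-(diethoxyphosphoryl)-4-(2-methoxyphenyl)butanoate (racemic)
Conditions: 12 (excess), NaH, DMF, 0 °C; then 11, 60 °C
Reagents that add atoms: none
Why: C-alkylation of the soft sodium phosphonoacetate anion with a primary iodide should favour substitution over elimination to the styrene, and the excess of 12 suppresses dialkylation; the new stereocentre is racemic and disappears in step 9.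

Step 9
Reactants: 13 phosphonate; 9 ring B aldehyde
Product: 14 ethyl (2E)-2-[2-(2-methoxyphenyl)ethyl]-3-[2,4,5-trimethoxy-3-methyl-6-(2-phenylethyl)phenyl]prop-2-enoate
Conditions: NaH, THF, 0 °C; then 9, reflux
Reagents that add atoms: none
Why: HWE olefination with an alpha-branched stabilised phosphonate adds reversibly and eliminates through the less crowded oxaphosphetane, placing the ester trans to the aryl group (E).

Step 10
Reactants: 14 (E)-enoate
Product: 15 (2E)-2-[2-(2-methoxyphenyl)ethyl]-3-[2,4,5-trimethoxy-3-methyl-6-(2-phenylethyl)phenyl]prop-2-enoic acid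
Conditions: KOH, EtOH/H2O, reflux; then aq. HCl
Reagents that add atoms: potassium hydroxide [K+].[OH-]
Why: Saponification of the hindered conjugated ester needs heat but leaves the aryl ethers and the thermodynamically preferred E geometry intact.

Step 11
Reactants: 16 ethoxyacetylene
Product: 17 1-ethoxyprop-1-yne
Conditions: NaNH2, NH3 (l), −33 °C; then MeI; distillation
Reagents that add atoms: iodomethane CI
Why: Alkylation of the sodium acetylide of an alkoxyalkyne with iodomethane is a standard SN2 route to 1-alkoxy-1-alkynes.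

Step 12
Reactants: 15 (E)-acid
Product: 19 (3E)-1-diazo-3-[2-(2-methoxyphenyl)ethyl]-4-[2,4,5-trimethoxy-3-methyl-6-(2-phenylethyl)phenyl]but-3-en-2-one, via acid chloride 18 (not isolated)
Conditions: (COCl)2, DMF (cat.), CH2Cl2, 0 °C to rt, evaporate; then CH2N2 (excess), Et2O, 0 °C
Reagents that add atoms: diazomethane C=[N+]=[N-]; oxalyl chloride O=C(Cl)C(=O)Cl (chlorine of 18 only)
Why: This is the Arndt–Eistert acylation of diazomethane by an acid chloride, with excess diazomethane scavenging HCl; the trisubstituted alkene, shielded by the di-ortho-substituted aryl group, should be too poor a dipolarophile to form pyrazoline at 0 °C.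

Step 13
Reactants: 19 (E)-diazoketone; 17 1-ethoxyprop-1-yne
Product: 24 3-ethoxy-5-[2-(2-methoxyphenyl)ethyl]-2-methyl-6-[2,4,5-trimethoxy-3-methyl-6-(2-phenylethyl)phenyl]phenol, via vinylketene 20 (not isolated), via cyclobutenone 21 (not isolated), via dienylketene 22 (not isolated), via cyclohexadienone 23 (not isolated)
Conditions: hν (254 nm, quartz), 17 (3 equiv), degassed ClCH2CH2Cl, rt; then 80 °C
Reagents that add atoms: none
Why: Light expels N2 from 19 and the alkenyl group migrates with retention of its geometry (photochemical Wolff rearrangement) to give vinylketene 20, whose ketene C=C adds to the ynol ether in a polar [2+2] cycloaddition, joining the ketene carbonyl carbon to the methyl-bearing alkyne carbon and the ketene alpha carbon to the ethoxy-bearing alkyne carbon, to give 4-alkenylcyclobutenone 21. On warming, reversible conrotatory 4π opening gives dienylketene 22, and the isomer with the alkenyl group rotated inward closes ring A by a thermally allowed disrotatory 6π electrocyclisation between the ketene carbon and the alkene carbon bearing ring B (the bond from the first carbonyl carbon to the axis carbon), after which enolisation of 23 gives the phenol, so the steric cost of the crowded axis is met only when aromaticity is gained. The closest known reaction type is the Danheiser benzannulation in its photochemical Wolff form with alkoxy- or siloxyalkynes. No stereocentre survives in the product and the axis arises racemic. The step needs one regiochemistry in the [2+2] event, and the polarisation of the ynol ether secures it because its methyl-bearing carbon is the nucleophilic terminus that attacks the electrophilic ketene carbonyl carbon. The E geometry of 19 keeps ring B on the outside of the triene terminus, so the bulky aryl group does not block the bond-forming trajectory.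

Step 14
Reactants: 24 biaryl phenol
Product: 25 2-ethoxy-6-[2-(2-methoxyphenyl)ethyl]-3-methyl-5-[2,4,5-trimethoxy-3-methyl-6-(2-phenylethyl)phenyl]cyclohexa-2,5-diene-1,4-dione
Conditions: (KSO3)2NO, KH2PO4, acetone/H2O, rt
Reagents that add atoms: potassium nitrosodisulfonate [K+].[K+].[O]N(S(=O)(=O)[O-])S(=O)(=O)[O-]
Why: In the Teuber oxidation one nitrosodisulfonate radical removes the phenolic hydrogen and a second couples at the only open ring carbon, which lies para to the oxygen, giving the para-quinone; ring B has no free hydroxyl and is untouched.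

Step 15
Reactants: 25 ring A quinone
Product: 26 2-ethoxy-5-[4-methoxy-5-methyl-3,6-dioxo-2-(2-phenylethyl)cyclohexa-1,4-dien-1-yl]-6-[2-(2-methoxyphenyl)ethyl]-3-methylcyclohexa-2,5-diene-1,4-dione
Conditions: (NH4)2Ce(NO3)6, MeCN/H2O, 0 °C
Reagents that add atoms: water O
Why: Oxidative demethylation by tetravalent cerium removes an electron from the electron-rich ring B, water adds at the two para-related methoxy carbons (one next to the phenethyl carbon, one next to the axis carbon) and methanol is lost, giving the para-quinone with the middle methoxy retained; the anisole ring and the quinone ring A are too electron-poor to compete.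

Step 16
Reactants: 26 bis-quinone diether
Product: 27 2-hydroxy-5-[4-hydroxy-5-methyl-3,6-dioxo-2-(2-phenylethyl)cyclohexa-1,4-dien-1-yl]-6-[2-(2-methoxyphenyl)ethyl]-3-methylcyclohexa-2,5-diene-1,4-dione (CNP0202346.0)
Conditions: NaOH, THF/H2O, 0 °C to rt; then aq. HCl
Reagents that add atoms: sodium hydroxide [Na+].[OH-]
Why: Both alkoxyquinones are vinylogous esters, so hydroxide addition–elimination at the ethoxy-bearing carbon of ring A and the methoxy-bearing carbon of ring B gives the stabilised hydroxyquinone anions, while the aryl methyl ether of the side chain cannot react this way.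

**Compound list**

1 | 3,5-dimethoxy-4-methylbenzaldehyde | Cc1c(OC)cc(C=O)cc1OC | starting material
2 | diethyl benzylphosphonate | CCOP(=O)(Cc1ccccc1)OCC | starting material
3 | 1,3-dimethoxy-2-methyl-5-[(E)-2-phenylethenyl]benzene | COc1cc(/C=C/c2ccccc2)cc(OC)c1C | intermediate
4 | 1,3-dimethoxy-2-methyl-5-(2-phenylethyl)benzene | COc1cc(CCc2ccccc2)cc(OC)c1C | intermediate
5 | 2,4-dimethoxy-3-methyl-6-(2-phenylethyl)benzaldehyde | O=Cc1c(CCc2ccccc2)cc(OC)c(C)c1OC | intermediate
6 | 2,4-dimethoxy-3-methyl-6-(2-phenylethyl)phenyl formate | O=COc1c(CCc2ccccc2)cc(OC)c(C)c1OC | intermediate (not isolated)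
7 | 2,4-dimethoxy-3-methyl-6-(2-phenylethyl)phenol | Oc1c(CCc2ccccc2)cc(OC)c(C)c1OC | intermediate
8 | 1,3,4-trimethoxy-2-methyl-5-(2-phenylethyl)benzene | COc1c(CCc2ccccc2)cc(OC)c(C)c1OC | intermediate
9 | 2,4,5-trimethoxy-3-methyl-6-(2-phenylethyl)benzaldehyde | O=Cc1c(CCc2ccccc2)c(OC)c(OC)c(C)c1OC | intermediate
10 | 2-(2-methoxyphenyl)ethanol | COc1ccccc1CCO | starting material
11 | 1-(2-iodoethyl)-2-methoxybenzene | COc1ccccc1CCI | intermediate
12 | triethyl phosphonoacetate | CCOC(=O)CP(=O)(OCC)OCC | starting material
13 | ethyl 2-(diethoxyphosphoryl)-4-(2-methoxyphenyl)butanoate (racemic) | CCOC(=O)C(CCc1ccccc1OC)P(=O)(OCC)OCC | intermediate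
14 | ethyl (2E)-2-[2-(2-methoxyphenyl)ethyl]-3-[2,4,5-trimethoxy-3-methyl-6-(2-phenylethyl)phenyl]prop-2-enoate | CCOC(=O)/C(CCc1ccccc1OC)=C/c1c(CCc2ccccc2)c(OC)c(OC)c(C)c1OC | intermediate
15 | (2E)-2-[2-(2-methoxyphenyl)ethyl]-3-[2,4,5-trimethoxy-3-methyl-6-(2-phenylethyl)phenyl]prop-2-enoic acid | OC(=O)/C(CCc1ccccc1OC)=C/c1c(CCc2ccccc2)c(OC)c(OC)c(C)c1OC | intermediate
16 | ethoxyacetylene (ethoxyethyne) | C#COCC | starting material
17 | 1-ethoxyprop-1-yne | CC#COCC | intermediate
18 | (2E)-2-[2-(2-methoxyphenyl)ethyl]-3-[2,4,5-trimethoxy-3-methyl-6-(2-phenylethyl)phenyl]prop-2-enoyl chloride | ClC(=O)/C(CCc1ccccc1OC)=C/c1c(CCc2ccccc2)c(OC)c(OC)c(C)c1OC | intermediate (not isolated)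
19 | (3E)-1-diazo-3-[2-(2-methoxyphenyl)ethyl]-4-[2,4,5-trimethoxy-3-methyl-6-(2-phenylethyl)phenyl]but-3-en-2-one | [N-]=[N+]=CC(=O)/C(CCc1ccccc1OC)=C/c1c(CCc2ccccc2)c(OC)c(OC)c(C)c1OC | intermediate
20 | (3E)-3-[2-(2-methoxyphenyl)ethyl]-4-[2,4,5-trimethoxy-3-methyl-6-(2-phenylethyl)phenyl]buta-1,3-dien-1-one (vinylketene) | O=C=C/C(CCc1ccccc1OC)=C/c1c(CCc2ccccc2)c(OC)c(OC)c(C)c1OC | intermediate (not isolated)
21 | 3-ethoxy-4-{(1E)-4-(2-methoxyphenyl)-1-[2,4,5-trimethoxy-3-methyl-6-(2-phenylethyl)phenyl]but-1-en-2-yl}-2-methylcyclobut-2-en-1-one (racemic) | O=C1C(C)=C(OCC)C1/C(CCc2ccccc2OC)=C/c2c(CCc3ccccc3)c(OC)c(OC)c(C)c2OC | intermediate (not isolated)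
22 | (3E,5E)-3-ethoxy-5-[2-(2-methoxyphenyl)ethyl]-2-methyl-6-[2,4,5-trimethoxy-3-methyl-6-(2-phenylethyl)phenyl]hexa-1,3,5-trien-1-one (dienylketene) | O=C=C(C)/C(OCC)=C\C(CCc1ccccc1OC)=C\c1c(CCc2ccccc2)c(OC)c(OC)c(C)c1OC | intermediate (not isolated)
23 | 3-ethoxy-5-[2-(2-methoxyphenyl)ethyl]-2-methyl-6-[2,4,5-trimethoxy-3-methyl-6-(2-phenylethyl)phenyl]cyclohexa-2,4-dien-1-one (racemic) | O=C1C(C)=C(OCC)C=C(CCc2ccccc2OC)C1c1c(CCc2ccccc2)c(OC)c(OC)c(C)c1OC | intermediate (not isolated)
24 | 3-ethoxy-5-[2-(2-methoxyphenyl)ethyl]-2-methyl-6-[2,4,5-trimethoxy-3-methyl-6-(2-phenylethyl)phenyl]phenol | COc1ccccc1CCc1cc(OCC)c(C)c(O)c1-c1c(CCc2ccccc2)c(OC)c(OC)c(C)c1OC | intermediate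
25 | 2-ethoxy-6-[2-(2-methoxyphenyl)ethyl]-3-methyl-5-[2,4,5-trimethoxy-3-methyl-6-(2-phenylethyl)phenyl]cyclohexa-2,5-diene-1,4-dione | COc1ccccc1CCC1=C(c2c(CCc3ccccc3)c(OC)c(OC)c(C)c2OC)C(=O)C(C)=C(OCC)C1=O | intermediate
26 | 2-ethoxy-5-[4-methoxy-5-methyl-3,6-dioxo-2-(2-phenylethyl)cyclohexa-1,4-dien-1-yl]-6-[2-(2-methoxyphenyl)ethyl]-3-methylcyclohexa-2,5-diene-1,4-dione | COc1ccccc1CCC1=C(C2=C(CCc3ccccc3)C(=O)C(OC)=C(C)C2=O)C(=O)C(C)=C(OCC)C1=O | intermediate
27 | 2-hydroxy-5-[4-hydroxy-5-methyl-3,6-dioxo-2-(2-phenylethyl)cyclohexa-1,4-dien-1-yl]-6-[2-(2-methoxyphenyl)ethyl]-3-methylcyclohexa-2,5-diene-1,4-dione (CNP0202346.0) | COc1ccccc1CCC1=C(C2=C(CCc3ccccc3)C(=O)C(O)=C(C)C2=O)C(=O)C(C)=C(O)C1=O | target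

**Step count**

Total: 16 steps. Longest linear sequence: 13 steps (1–6, 9, 10, 12, 13, 14, 15, 16).

**Steps most likely to fail**

Step 13. Several things could go wrong. The three arene chromophores and the phenol product compete for 254 nm light, the styrene-type C=C may photoisomerise, the s-trans rotamer of the diazoketone may divert to carbene chemistry, and the ethyl ynol ether may lose ethylene by retro-ene reaction during the thermal stage. The fallback makes the same vinylketene without light. It sets out from 19, whose Wolff rearrangement would be run in the dark with PhCO2Ag (cat.) and Et3N in THF/H2O, so that water traps the ketene as (3E)-3-[2-(2-methoxyphenyl)ethyl]-4-[2,4,5-trimethoxy-3-methyl-6-(2-phenylethyl)phenyl]but-3-enoic acid F1. Treatment with (COCl)2 and DMF (cat.) would give (3E)-3-[2-(2-methoxyphenyl)ethyl]-4-[2,4,5-trimethoxy-3-methyl-6-(2-phenylethyl)phenyl]but-3-enoyl chloride F2. Slow addition of Et3N to F2 and 17 in CH2Cl2 at rt would release vinylketene 20 by dehydrochlorination, and its [2+2] cycloaddition returns to the route at cyclobutenone 21. Heating 21 in toluene at 80–110 °C then leads through 22 and 23 to 24.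

Step 12. Diazomethane may add as a 1,3-dipole across the conjugated C=C in competition with C-acylation, and HCl may isomerise the alkene during acid chloride formation. The fallback avoids both the acid chloride and diazomethane. It sets out from 15, which with MeLi (2.2 equiv) in THF at −78 to 0 °C should give the methyl ketone (3E)-3-[2-(2-methoxyphenyl)ethyl]-4-[2,4,5-trimethoxy-3-methyl-6-(2-phenylethyl)phenyl]but-3-en-2-one F3. Kinetic enolisation with LiN(SiMe3)2 at −78 °C and trapping with CF3CO2CH2CF3 would give, after an aqueous HCl quench, (5E)-1,1,1-trifluoro-5-[2-(2-methoxyphenyl)ethyl]-6-[2,4,5-trimethoxy-3-methyl-6-(2-phenylethyl)phenyl]hex-5-ene-2,4-dione F4, used crude. Detrifluoroacetylative diazo transfer with MsN3, Et3N and H2O in MeCN returns to the route at 19.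

Step 16. Hydroxide may degrade the bis-quinone faster than the second ether is cleaved, by deprotonating the CH2 groups on the quinone rings to quinone-methide tautomers or by attacking carbonyl carbons. The fallback reorders the endgame so that hydroxide never meets a bis-quinone. It sets out from 25, where ring B is still an inert arene. NaOH in THF/H2O followed by aq. HCl would hydrolyse the single ethoxyquinone to 2-hydroxy-6-[2-(2-methoxyphenyl)ethyl]-3-methyl-5-[2,4,5-trimethoxy-3-methyl-6-(2-phenylethyl)phenyl]cyclohexa-2,5-diene-1,4-dione F5. Oxidation of ring B with (NH4)2Ce(NO3)6 in MeCN/H2O would give 2-hydroxy-5-[4-methoxy-5-methyl-3,6-dioxo-2-(2-phenylethyl)cyclohexa-1,4-dien-1-yl]-6-[2-(2-methoxyphenyl)ethyl]-3-methylcyclohexa-2,5-diene-1,4-dione F6. The one remaining methoxyquinone would be cleaved under acid catalysis (aq. HClO4, dioxane, 50 °C), returning to the route at 27.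

Further compounds
F1 | step 13 | (3E)-3-[2-(2-methoxyphenyl)ethyl]-4-[2,4,5-trimethoxy-3-methyl-6-(2-phenylethyl)phenyl]but-3-enoic acid | OC(=O)C/C(CCc1ccccc1OC)=C/c1c(CCc2ccccc2)c(OC)c(OC)c(C)c1OC
F2 | step 13 | (3E)-3-[2-(2-methoxyphenyl)ethyl]-4-[2,4,5-trimethoxy-3-methyl-6-(2-phenylethyl)phenyl]but-3-enoyl chloride | ClC(=O)C/C(CCc1ccccc1OC)=C/c1c(CCc2ccccc2)c(OC)c(OC)c(C)c1OC
F3 | step 12 | (3E)-3-[2-(2-methoxyphenyl)ethyl]-4-[2,4,5-trimethoxy-3-methyl-6-(2-phenylethyl)phenyl]but-3-en-2-one | CC(=O)/C(CCc1ccccc1OC)=C/c1c(CCc2ccccc2)c(OC)c(OC)c(C)c1OC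
F4 | step 12 | (5E)-1,1,1-trifluoro-5-[2-(2-methoxyphenyl)ethyl]-6-[2,4,5-trimethoxy-3-methyl-6-(2-phenylethyl)phenyl]hex-5-ene-2,4-dione | FC(F)(F)C(=O)CC(=O)/C(CCc1ccccc1OC)=C/c1c(CCc2ccccc2)c(OC)c(OC)c(C)c1OC
F5 | step 16 | 2-hydroxy-6-[2-(2-methoxyphenyl)ethyl]-3-methyl-5-[2,4,5-trimethoxy-3-methyl-6-(2-phenylethyl)phenyl]cyclohexa-2,5-diene-1,4-dione | COc1ccccc1CCC1=C(c2c(CCc3ccccc3)c(OC)c(OC)c(C)c2OC)C(=O)C(C)=C(O)C1=O
F6 | step 16 | 2-hydroxy-5-[4-methoxy-5-methyl-3,6-dioxo-2-(2-phenylethyl)cyclohexa-1,4-dien-1-yl]-6-[2-(2-methoxyphenyl)ethyl]-3-methylcyclohexa-2,5-diene-1,4-dione | COc1ccccc1CCC1=C(C2=C(CCc3ccccc3)C(=O)C(OC)=C(C)C2=O)C(=O)C(C)=C(O)C1=O
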